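Ring A (the alkynyl cyclohexenol: C1 CMe2, C2, C3 CHOH, C4, C5 CMe, C6 alkynyl carbon) is traced back to a ketone at C6, which makes C1 and C5 enolate carbons and C2–C3–C4 a glycerol-derived 1,3-dielectrophile whose only stereocentre, C3, lies between two CH2 groups. The key step joins C1–C2 and C4–C5 in one pot: an enone-derived, regio-defined enolate is alkylated by a chiral chloro triflate and the second enolate closes on the chloride, so the OTf/Cl order encodes the C3 configuration. The ketone's enol triflate serves ring A (Sonogashira) and the triol ring C (via an ethynyl epoxide); Suzuki, Sonogashira–lactonisation (butenolide ring B) and Stille couplings finish.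

Key step: step 2

Remark: (S)-3-chloropropane-1,2-diol, 2-methylpent-1-en-3-one and (E)-3-methylpent-2-en-4-yn-1-ol are taken as catalogue chemicals.
Remark on locants: ring A carbons are C1–C6 as above; the chain runs from C7 (alkyne carbon on ring A) to C17, and C18 is the ylidene-bearing carbon of ring B; ring C carries C3′, C5′, C6′ and the C7′=C8′ vinyl link.

Step 1
Reactants: 1 (S)-3-chloropropane-1,2-diol
Product: 3 (2S)-2-[(tert-butyldimethylsilyl)oxy]-3-chloropropyl trifluoromethanesulfonate, via hydroxy triflate 2 (not isolated)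
Conditions: Tf2O (1.05 equiv), 2,6-lutidine, CH2Cl2, −78 °C; then t-BuMe2SiOTf, −78 → 0 °C; used at once
Reagents that add atoms: triflic anhydride O=S(=O)(OS(=O)(=O)C(F)(F)F)C(F)(F)F; tert-butyldimethylsilyl triflate CC(C)(C)[Si](C)(C)OS(=O)(=O)C(F)(F)F
Why: One-pot triflation–silylation of a 1,2-diol: the primary hydroxyl is sulfonylated much faster than the secondary one at −78 °C, the silyl triflate then caps the secondary hydroxyl, and the stereocentre is not touched.

Step 2
Reactants: 4 2-methylpent-1-en-3-one; 3 (2S)-2-[(tert-butyldimethylsilyl)oxy]-3-chloropropyl trifluoromethanesulfonate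
Product: 8 (4R)-4-[(tert-butyldimethylsilyl)oxy]-2,2,6-trimethylcyclohexan-1-one as a mixture of epimers at the methyl-bearing carbon, via lithium enolate 5 (not isolated), via chloro ketone 6 (not isolated), via chloro ketone enolate 7 (not isolated)
Conditions: LiBH(s-Bu)3 (1.0 equiv), THF, −78 °C, slow addition of 4; then 3, −78 → −20 °C; then LiN(i-Pr)2 (2.2 equiv), LiI (cat.), DMPU, −78 → 25 °C
Reagents that add atoms: none
Why: Conjugate hydride delivery from LiBH(s-Bu)3 to the unsubstituted methylene of 4 should give only the tetrasubstituted enolate 5 (the isopropyl-side enolate that deprotonation could not supply cleanly), whose carbon displaces the triflate of 3, by far the better leaving group, to make the quaternary C1–C2 bond and chloro ketone 6. LiN(i-Pr)2 can then enolise 6 only toward the ethyl group, and enolate 7 closes ring A by an iodide-assisted 6-(enolendo)-exo-tet SN2 displacement of chloride, forming C4–C5. The closest known reaction type is the reductive alkylation of enones through trialkylborohydride-derived enolates followed by intramolecular ketone enolate alkylation, that is an α,α′-annulation of a ketone with a 1,3-dielectrophile. The C3 stereocentre comes unchanged from 1, and the OTf/Cl reactivity order decides which CH2 of 3 ends at C1 and which at C5, hence the R configuration in the ring; the new centre at C5 forms as a mixture and is erased in step 3. The step needs C- over O-alkylation and no enolate scrambling, which the boron-bound lithium enolate 5, the single enolisable site of 6 and the six-membered carbon-centred closure should secure.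

Step 3
Reactants: 8 (4R)-4-[(tert-butyldimethylsilyl)oxy]-2,2,6-trimethylcyclohexan-1-one
Product: 10 (4R)-4-[(tert-butyldimethylsilyl)oxy]-2,6,6-trimethylcyclohex-1-en-1-yl trifluoromethanesulfonate, via potassium enolate 9 (not isolated)
Conditions: KN(SiMe3)2, THF, −78 °C; then PhNTf2, −78 → 0 °C
Reagents that add atoms: N-phenylbis(trifluoromethanesulfonimide) O=S(=O)(N(c1ccccc1)S(=O)(=O)C(F)(F)F)C(F)(F)F
Why: Enol triflate formation: 8 can enolise only toward the methyl-bearing carbon because the other α-carbon is quaternary, so both epimers should converge on one tetrasubstituted enol triflate (the C5=C6 bond of ring A).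

Step 4
Reactants: 10 (4R)-4-[(tert-butyldimethylsilyl)oxy]-2,6,6-trimethylcyclohex-1-en-1-yl trifluoromethanesulfonate; 11 ethynyltrimethylsilane
Product: 12 tert-butyldimethyl({(1R)-3,5,5-trimethyl-4-[(trimethylsilyl)ethynyl]cyclohex-3-en-1-yl}oxy)silane
Conditions: Pd(PPh3)4 (5 mol %), CuI (10 mol %), i-Pr2NH, DMF, 50 °C
Reagents that add atoms: none
Why: Sonogashira coupling of the hindered enol triflate with a terminal alkyne installs the two carbons that become C7′ and C8′ without touching the stereocentre.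

Step 5
Reactants: 12 tert-butyldimethyl({(1R)-3,5,5-trimethyl-4-[(trimethylsilyl)ethynyl]cyclohex-3-en-1-yl}oxy)silane
Product: 13 (1R)-4-ethynyl-3,5,5-trimethylcyclohex-3-en-1-ol
Conditions: Bu4NF (2.5 equiv), THF, 0 → 25 °C
Reagents that add atoms: none
Why: Fluoride desilylation cleaves the C-silyl and the O-silyl group together, freeing the terminal alkyne and the hydroxyl that directs step 6.

Step 6
Reactants: 13 (1R)-4-ethynyl-3,5,5-trimethylcyclohex-3-en-1-ol
Product: 14 (1S,3S,6S)-6-ethynyl-1,5,5-trimethyl-7-oxabicyclo[4.1.0]heptan-3-ol (epoxide oxygen cis to the hydroxyl)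
Conditions: VO(acac)2 (5 mol %), t-BuOOH, CH2Cl2, 0 → 25 °C
Reagents that add atoms: tert-butyl hydroperoxide CC(C)(C)OO
Why: Homoallylic-hydroxyl-directed vanadium-catalysed epoxidation: the vanadate ester of the ring hydroxyl should deliver oxygen to the alkene face cis to it, which sets C5′ and C6′ relative to C3′.

Step 7
Reactants: 14 (1S,3S,6S)-6-ethynyl-1,5,5-trimethyl-7-oxabicyclo[4.1.0]heptan-3-ol
Product: 15 (1S,2R,4S)-1-ethynyl-2,6,6-trimethylcyclohexane-1,2,4-triol
Conditions: HClO4 (cat., 0.1 M aq), THF–H2O 3:1, 0 °C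
Reagents that add atoms: water O
Why: Acid-catalysed epoxide hydrolysis with inversion at C5′, the epoxide carbon that is neither deactivated by the ethynyl group nor shielded by the gem-dimethyl carbon, should give the trans-5′,6′-diol with 5′-OH anti and 6′-OH syn to 3′-OH.

Step 8
Reactants: 15 (1S,2R,4S)-1-ethynyl-2,6,6-trimethylcyclohexane-1,2,4-triol
Product: 16 (1R,2R,4S)-2,6,6-trimethyl-1-[(E)-2-(tributylstannyl)ethenyl]cyclohexane-1,2,4-triol
Conditions: Bu3SnH (1.2 equiv), PdCl2(PPh3)2 (2 mol %), THF, 0 °C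
Reagents that add atoms: tributyltin hydride CCCC[SnH](CCCC)CCCC
Why: Palladium-catalysed syn-hydrostannation should place tin on the unhindered terminal carbon of the tertiary propargylic alcohol, giving the (E)-vinylstannane.

Step 9
Reactants: 17 (E)-3-methylpent-2-en-4-yn-1-ol
Product: 18 (E)-3-methylpent-2-en-4-ynal
Conditions: MnO2 (excess), CH2Cl2, 25 °C; used as a solution
Reagents that add atoms: none
Why: Allylic alcohol oxidation with manganese dioxide is chemoselective and leaves the (E)-enyne geometry intact.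

Step 10
Reactants: 18 (E)-3-methylpent-2-en-4-ynal
Product: 19 (1E,3E)-1-iodo-4-methylhexa-1,3-dien-5-yne
Conditions: CHI3, CrCl2, THF, 0 °C, dark
Reagents that add atoms: iodoform IC(I)I
Why: Takai olefination should give the (E)-vinyl iodide (C13=C14) and tolerates the terminal alkyne.

Step 11
Reactants: 18 (E)-3-methylpent-2-en-4-ynal
Product: 20 4,4,5,5-tetramethyl-2-[(1E,3E)-4-methylhexa-1,3-dien-5-yn-1-yl]-1,3,2-dioxaborolane
Conditions: Cl2CHBpin, CrCl2, LiI (additive), THF, 25 °C
Reagents that add atoms: 2-(dichloromethyl)-4,4,5,5-tetramethyl-1,3,2-dioxaborolane ClC(Cl)B1OC(C)(C)C(C)(C)O1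
Why: Takai–Utimoto boryl-olefination should turn the same aldehyde into the (E)-alkenylboronate (C11=C12) under non-basic conditions.

Step 12
Reactants: 10 (4R)-4-[(tert-butyldimethylsilyl)oxy]-2,6,6-trimethylcyclohex-1-en-1-yl trifluoromethanesulfonate; 20 4,4,5,5-tetramethyl-2-[(1E,3E)-4-methylhexa-1,3-dien-5-yn-1-yl]-1,3,2-dioxaborolane
Product: 21 tert-butyldimethyl({(1R)-3,5,5-trimethyl-4-[(3E,5E)-3-methyl-6-(4,4,5,5-tetramethyl-1,3,2-dioxaborolan-2-yl)hexa-3,5-dien-1-yn-1-yl]cyclohex-3-en-1-yl}oxy)silane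
Conditions: Pd(PPh3)4 (5 mol %), CuI (10 mol %), i-Pr2NH, DMF (dry), 25–40 °C
Reagents that add atoms: none
Why: Sonogashira coupling forms the C6–C7 bond of ring A, and the pinacol boronate should be inert under anhydrous amine conditions.

Step 13
Reactants: 21 tert-butyldimethyl({(1R)-3,5,5-trimethyl-4-[(3E,5E)-3-methyl-6-(4,4,5,5-tetramethyl-1,3,2-dioxaborolan-2-yl)hexa-3,5-dien-1-yn-1-yl]cyclohex-3-en-1-yl}oxy)silane; 19 (1E,3E)-1-iodo-4-methylhexa-1,3-dien-5-yne
Product: 22 tert-butyl({(1R)-4-[(3E,5E,7E,9E)-3,10-dimethyldodeca-3,5,7,9-tetraene-1,11-diyn-1-yl]-3,5,5-trimethylcyclohex-3-en-1-yl}oxy)dimethylsilane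
Conditions: PdCl2(dppf) (5 mol %), K3PO4 (aq), THF, 25 °C, dark
Reagents that add atoms: none
Why: Suzuki–Miyaura coupling joins the two (E,E)-dienyl halves at C12–C13 with retention of both geometries and without iodine or heat, which could isomerise the C9=C10 enyne bond.

Step 14
Reactants: 22 tert-butyl({(1R)-4-[(3E,5E,7E,9E)-3,10-dimethyldodeca-3,5,7,9-tetraene-1,11-diyn-1-yl]-3,5,5-trimethylcyclohex-3-en-1-yl}oxy)dimethylsilane
Product: 23 (1R)-4-[(3E,5E,7E,9E)-3,10-dimethyldodeca-3,5,7,9-tetraene-1,11-diyn-1-yl]-3,5,5-trimethylcyclohex-3-en-1-ol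
Conditions: Bu4NF, THF, 0 °C, dark
Reagents that add atoms: none
Why: Fluoride desilylation frees the ring A hydroxyl before the base- and fluoride-sensitive butenolide is built.

Step 15
Reactants: 24 propiolic acid
Product: 25 (E)-2,3-dibromoprop-2-enoic acid
Conditions: Br2 (1.0 equiv), CHCl3, 25 °C, dark
Reagents that add atoms: bromine BrBr
Why: Anti addition of bromine to the alkyne should give the (E)-dibromo acid, in which the C3 bromine is cis to the carboxyl group.

Step 16
Reactants: 23 (1R)-4-[(3E,5E,7E,9E)-3,10-dimethyldodeca-3,5,7,9-tetraene-1,11-diyn-1-yl]-3,5,5-trimethylcyclohex-3-en-1-ol; 25 (E)-2,3-dibromoprop-2-enoic acid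
Product: 27 (5Z)-3-bromo-5-{(2E,4E,6E,8E)-11-[(4R)-4-hydroxy-2,6,6-trimethylcyclohex-1-en-1-yl]-2,9-dimethylundeca-2,4,6,8-tetraen-10-yn-1-ylidene}furan-2(5H)-one, via enynoic acid 26 (not isolated)
Conditions: PdCl2(PPh3)2 (5 mol %), CuI (10 mol %), Et3N, MeCN, 25 °C, dark, no oxygen
Reagents that add atoms: none
Why: Tandem Sonogashira coupling–lactonisation: coupling at the more reactive C3–Br gives acid 26, whose cis carboxylate should add 5-exo-dig and anti across the alkyne to give the (Z)-ylidenebutenolide with the ring bromine retained.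

Step 17
Reactants: 27 (5Z)-3-bromo-5-{(2E,4E,6E,8E)-11-[(4R)-4-hydroxy-2,6,6-trimethylcyclohex-1-en-1-yl]-2,9-dimethylundeca-2,4,6,8-tetraen-10-yn-1-ylidene}furan-2(5H)-one; 16 (1R,2R,4S)-2,6,6-trimethyl-1-[(E)-2-(tributylstannyl)ethenyl]cyclohexane-1,2,4-triol
Product: 28 (5Z)-5-{(2E,4E,6E,8E)-11-[(4R)-4-hydroxy-2,6,6-trimethylcyclohex-1-en-1-yl]-2,9-dimethylundeca-2,4,6,8-tetraen-10-yn-1-ylidene}-3-{(E)-2-[(1R,2R,4S)-1,2,4-trihydroxy-2,6,6-trimethylcyclohexyl]ethenyl}furan-2(5H)-one (CNP0163979.1)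
Conditions: Pd2(dba)3 (2.5 mol %), AsPh3 (20 mol %), NMP, 25 °C, dark
Reagents that add atoms: none
Why: Stille coupling of the 3-bromobutenolide with the (E)-vinylstannane should form the last C–C bond with retention of alkene geometry under neutral conditions that tolerate the four free hydroxyls.

Compound list
1 | (S)-3-chloropropane-1,2-diol | ClC[C@@H](O)CO | starting material
2 | (2S)-3-chloro-2-hydroxypropyl trifluoromethanesulfonate | ClC[C@@H](O)COS(=O)(=O)C(F)(F)F | intermediate
3 | (2S)-2-[(tert-butyldimethylsilyl)oxy]-3-chloropropyl trifluoromethanesulfonate | ClC[C@@H](O[Si](C)(C)C(C)(C)C)COS(=O)(=O)C(F)(F)F | intermediate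
4 | 2-methylpent-1-en-3-one | CCC(=O)C(C)=C | starting material
5 | lithium 2-methylpent-2-en-3-olate (bound to tri-sec-butylborane) | CCC([O-])=C(C)C.[Li+] | intermediate
6 | (6S)-6-[(tert-butyldimethylsilyl)oxy]-7-chloro-4,4-dimethylheptan-3-one | CCC(=O)C(C)(C)C[C@H](O[Si](C)(C)C(C)(C)C)CCl | intermediate
7 | lithium enolate of 6, enolised toward C2 of the heptanone | CC=C([O-])C(C)(C)C[C@H](O[Si](C)(C)C(C)(C)C)CCl.[Li+] | intermediate
8 | (4R)-4-[(tert-butyldimethylsilyl)oxy]-2,2,6-trimethylcyclohexan-1-one, both C6 epimers | CC1C[C@@H](O[Si](C)(C)C(C)(C)C)CC(C)(C)C1=O | intermediate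
9 | potassium (4R)-4-[(tert-butyldimethylsilyl)oxy]-2,6,6-trimethylcyclohex-1-en-1-olate | CC1=C([O-])C(C)(C)C[C@H](O[Si](C)(C)C(C)(C)C)C1.[K+] | intermediate
10 | (4R)-4-[(tert-butyldimethylsilyl)oxy]-2,6,6-trimethylcyclohex-1-en-1-yl trifluoromethanesulfonate | CC1=C(OS(=O)(=O)C(F)(F)F)C(C)(C)C[C@H](O[Si](C)(C)C(C)(C)C)C1 | intermediate
11 | ethynyltrimethylsilane | C#C[Si](C)(C)C | starting material
12 | tert-butyldimethyl({(1R)-3,5,5-trimethyl-4-[(trimethylsilyl)ethynyl]cyclohex-3-en-1-yl}oxy)silane | CC1=C(C#C[Si](C)(C)C)C(C)(C)C[C@H](O[Si](C)(C)C(C)(C)C)C1 | intermediate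
13 | (1R)-4-ethynyl-3,5,5-trimethylcyclohex-3-en-1-ol | CC1=C(C#C)C(C)(C)C[C@H](O)C1 | intermediate
14 | (1S,3S,6S)-6-ethynyl-1,5,5-trimethyl-7-oxabicyclo[4.1.0]heptan-3-ol, epoxide oxygen cis to the hydroxyl | C#C[C@@]12C(C)(C)C[C@H](O)C[C@]1(C)O2 | intermediate
15 | (1S,2R,4S)-1-ethynyl-2,6,6-trimethylcyclohexane-1,2,4-triol | C#C[C@@]1(O)C(C)(C)C[C@H](O)C[C@@]1(C)O | intermediate
16 | (1R,2R,4S)-2,6,6-trimethyl-1-[(E)-2-(tributylstannyl)ethenyl]cyclohexane-1,2,4-triol | CCCC[Sn](CCCC)(CCCC)/C=C/[C@@]1(O)C(C)(C)C[C@H](O)C[C@@]1(C)O | intermediate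
17 | (E)-3-methylpent-2-en-4-yn-1-ol | C#C/C(C)=C/CO | starting material
18 | (E)-3-methylpent-2-en-4-ynal | C#C/C(C)=C/C=O | intermediate
19 | (1E,3E)-1-iodo-4-methylhexa-1,3-dien-5-yne | C#C/C(C)=C/C=C/I | intermediate
20 | 4,4,5,5-tetramethyl-2-[(1E,3E)-4-methylhexa-1,3-dien-5-yn-1-yl]-1,3,2-dioxaborolane | C#C/C(C)=C/C=C/B1OC(C)(C)C(C)(C)O1 | intermediate
21 | tert-butyldimethyl({(1R)-3,5,5-trimethyl-4-[(3E,5E)-3-methyl-6-(4,4,5,5-tetramethyl-1,3,2-dioxaborolan-2-yl)hexa-3,5-dien-1-yn-1-yl]cyclohex-3-en-1-yl}oxy)silane | CC1=C(C#C/C(C)=C/C=C/B2OC(C)(C)C(C)(C)O2)C(C)(C)C[C@H](O[Si](C)(C)C(C)(C)C)C1 | intermediate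
22 | tert-butyl({(1R)-4-[(3E,5E,7E,9E)-3,10-dimethyldodeca-3,5,7,9-tetraene-1,11-diyn-1-yl]-3,5,5-trimethylcyclohex-3-en-1-yl}oxy)dimethylsilane | CC1=C(C#C/C(C)=C/C=C/C=C/C=C(C)/C#C)C(C)(C)C[C@H](O[Si](C)(C)C(C)(C)C)C1 | intermediate
23 | (1R)-4-[(3E,5E,7E,9E)-3,10-dimethyldodeca-3,5,7,9-tetraene-1,11-diyn-1-yl]-3,5,5-trimethylcyclohex-3-en-1-ol | CC1=C(C#C/C(C)=C/C=C/C=C/C=C(C)/C#C)C(C)(C)C[C@H](O)C1 | intermediate
24 | propiolic acid | C#CC(=O)O | starting material
25 | (E)-2,3-dibromoprop-2-enoic acid | OC(=O)/C(Br)=C\Br | intermediate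
26 | (2E,6E,8E,10E,12E)-2-bromo-15-[(4R)-4-hydroxy-2,6,6-trimethylcyclohex-1-en-1-yl]-6,13-dimethylpentadeca-2,6,8,10,12-pentaene-4,14-diynoic acid | CC1=C(C#C/C(C)=C/C=C/C=C/C=C(C)/C#C/C=C(/Br)C(=O)O)C(C)(C)C[C@H](O)C1 | intermediate
27 | (5Z)-3-bromo-5-{(2E,4E,6E,8E)-11-[(4R)-4-hydroxy-2,6,6-trimethylcyclohex-1-en-1-yl]-2,9-dimethylundeca-2,4,6,8-tetraen-10-yn-1-ylidene}furan-2(5H)-one | CC1=C(C#C/C(C)=C/C=C/C=C/C=C(C)/C=C2C=C(Br)C(=O)O/2)C(C)(C)C[C@H](O)C1 | intermediate
28 | (5Z)-5-{(2E,4E,6E,8E)-11-[(4R)-4-hydroxy-2,6,6-trimethylcyclohex-1-en-1-yl]-2,9-dimethylundeca-2,4,6,8-tetraen-10-yn-1-ylidene}-3-{(E)-2-[(1R,2R,4S)-1,2,4-trihydroxy-2,6,6-trimethylcyclohexyl]ethenyl}furan-2(5H)-one | CC1=C(C#C/C(C)=C/C=C/C=C/C=C(C)/C=C2C=C(/C=C/[C@@]3(O)C(C)(C)C[C@H](O)C[C@@]3(C)O)C(=O)O/2)C(C)(C)C[C@H](O)C1 | target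

Total step count: 17. Longest linear sequence: 9 steps (steps 1–8, then 17).

Steps most likely to fail

Step 2 (key step). The hydride may attack the carbonyl of 4 instead of its methylene, the hindered enolate may be alkylated on oxygen or may eliminate the triflate, and the ring closure may go through oxygen or stall at the chloride. The fallback sets out from 3 and rejoins the route at 8. The carbanion of isobutyronitrile (LiN(i-Pr)2, THF, −78 °C) would displace the triflate of 3 to give (4S)-4-[(tert-butyldimethylsilyl)oxy]-5-chloro-2,2-dimethylpentanenitrile F1. Ethyllithium (Et2O, −78 → 0 °C) would add to the nitrile, and brief cold aqueous HCl would hydrolyse the ketimine to chloro ketone 6, now isolated. LiN(i-Pr)2 with LiI in THF–DMPU would then close 6 to 8. The quaternary C1–C2 bond is thus made by nitrile-anion alkylation, and the ring closure becomes a separate step with only one possible enolate.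

Step 7. Ionisation of the protonated epoxide may lead to elimination or a 1,2-shift instead of hydration, or water may attack the wrong epoxide carbon. The fallback sets out from 14 and comes back at 15. Buffered acetolysis (CsOAc, acetic acid, 40 °C) would open the epoxide by carboxylate attack with inversion at C5′ to give (1R,2S,5S)-2-ethynyl-2,5-dihydroxy-1,3,3-trimethylcyclohexyl acetate F2. K2CO3 in methanol would then remove the acetate to give 15. This replaces acid-catalysed hydration by a buffered carboxylate substitution followed by ester cleavage.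

Step 16. The free acid may cyclise 6-endo to the pyranone, or the terminal alkyne may homocouple or oligomerise under the palladium–copper conditions before lactonisation. The fallback sets out from 25 and comes back at 27. Esterification (MeOH, H2SO4 cat.) would give methyl (E)-2,3-dibromoprop-2-enoate F3. Sonogashira coupling with 23 at C3 (PdCl2(PPh3)2, CuI, Et3N, MeCN) would give methyl (2E,6E,8E,10E,12E)-2-bromo-15-[(4R)-4-hydroxy-2,6,6-trimethylcyclohex-1-en-1-yl]-6,13-dimethylpentadeca-2,6,8,10,12-pentaene-4,14-diynoate F4. LiOH in THF–water at 0 °C would give acid 26, now isolated, and AgNO3 (10 mol %) in acetone would close it 5-exo-dig to 27. Coupling and ring closure are thereby separated, and the ring closure is handed to a silver catalyst.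

Further compounds
F1 | step 2 | (4S)-4-[(tert-butyldimethylsilyl)oxy]-5-chloro-2,2-dimethylpentanenitrile | N#CC(C)(C)C[C@H](O[Si](C)(C)C(C)(C)C)CCl
F2 | step 7 | (1R,2S,5S)-2-ethynyl-2,5-dihydroxy-1,3,3-trimethylcyclohexyl acetate | C#C[C@@]1(O)C(C)(C)C[C@H](O)C[C@@]1(C)OC(C)=O
F3 | step 16 | methyl (E)-2,3-dibromoprop-2-enoate | COC(=O)/C(Br)=C\Br
F4 | step 16 | methyl (2E,6E,8E,10E,12E)-2-bromo-15-[(4R)-4-hydroxy-2,6,6-trimethylcyclohex-1-en-1-yl]-6,13-dimethylpentadeca-2,6,8,10,12-pentaene-4,14-diynoate | CC1=C(C#C/C(C)=C/C=C/C=C/C=C(C)/C#C/C=C(/Br)C(=O)OC)C(C)(C)C[C@H](O)C1
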